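**Retrosynthetic overview**
1. The Z-ester comes last: target ⇐ E→Z photoisomerisation of the E-coumarate ⇐ C15–O ester bond (Mitsunobu) between the labd-7-ene-2α,15-diol and p-coumaric acid.
2. The Δ7 alkene ⇐ tertiary 8α-acetate (thermal elimination to the exocyclic alkene, then cobalt-hydride isomerisation exo → endo).
3. Key bond: C2–O, with the C2 stereocentre ⇐ direct α-face C–H hydroxylation of the saturated labdane 8α,15-diacetate (new).
4. That diacetate ⇐ (−)-sclareol by diacetylation, palladium-catalysed allylic acetate transposition (C13–O → C15–O) and catalyst-controlled hydrogenation (C13).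
5. No ring is built and no C–C bond is formed: rings A and B (trans-decalin, C5/C9/C10) and all twenty terpenoid carbons come with sclareol.

Assumption: the SMILES is read as a normal-series labdane (5α-H, 9α-H, 10β-CH3; 5S,9S,10S) with an equatorial 2α-OH (2S), 13S, and a (Z)-p-coumarate on O-15; labdane numbering is used throughout.

**Step 1**
Reactants: 1 (−)-sclareol, (13R)-labd-14-ene-8α,13-diol
Product: 2 sclareol diacetate, (13R)-labd-14-ene-8α,13-diyl diacetate
Conditions: AcCl, PhNMe2, CH2Cl2, 0 °C to rt, 24 h
Reagents that add atoms: acetyl chloride, CC(Cl)=O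
Why: O-acylation of both tertiary alcohols with acetyl chloride buffered by the weak base N,N-dimethylaniline is the standard route to sclareol diacetate, avoids acid-induced ionisation of the tertiary allylic centre and touches no stereocentre.

**Step 2**
Reactants: 2 sclareol diacetate
Product: 3 (13E)-labd-13-ene-8α,15-diyl diacetate
Conditions: PdCl2(MeCN)2 (5 mol %), THF, rt, 3 h; AgNO3–SiO2 chromatography
Reagents that add atoms: none
Why: The [3,3] allylic acetate transposition catalysed by divalent palladium (cyclisation-induced rearrangement, known for sclareol diacetate and linalyl acetate) moves the acetoxy group from tertiary C13 to primary C15 and gives the trisubstituted E-alkene as the major isomer, while the minor 13Z isomer is separated and can be converged later with the antipodal hydrogenation catalyst.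

**Step 3**
Reactants: 3 (13E)-labd-13-ene-8α,15-diyl diacetate
Product: 4 (13S)-labdane-8α,15-diyl diacetate
Conditions: [Ir(cod)(L)]BArF (1 mol %; L = (R)-2-phenyl-8-[(di-tert-butylphosphanyl)oxy]-5,6,7,8-tetrahydroquinoline, BArF = B[3,5-(CF3)2C6H3]4), H2 (50 bar), CH2Cl2, rt, 16 h
Reagents that add atoms: none
Why: Iridium N,P-ligand-catalysed asymmetric hydrogenation of a trialkyl-substituted E-allylic acetate (as in the farnesyl and tocotrienyl series) sets C13 as S by catalyst control because the ring stereocentres are too remote to interfere, the ligand antipode being fixed beforehand as the one that turns (E)-geranyl acetate into (S)-citronellyl acetate.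

**Step 4**
Reactants: 4 (13S)-labdane-8α,15-diyl diacetate
Product: 5 (13S)-2α-hydroxylabdane-8α,15-diyl diacetate
Conditions: Mn(OTf)2(TIPSmcp) (2 mol %, its enantiomer matched to 4; TIPSmcp = trans-N,N′-dimethyl-N,N′-bis{[5-(triisopropylsilyl)pyridin-2-yl]methyl}cyclohexane-1,2-diamine), 50% aq. H2O2 (1.5 equiv, syringe pump, 1 h), AcOH (5 equiv), HFIP, 0 °C; unreacted 4 recovered
Reagents that add atoms: hydrogen peroxide, OO
Why: Proposed new method: site-, face- and oxidation-level-selective hydroxylation of the C2 methylene of a labdane diester that also carries an acyclic tertiary C–H, in which the electrophilic pentavalent manganese-oxo carboxylate (from the divalent precatalyst, H2O2 and AcOH) abstracts the equatorial 2α-H because C2 is the only ring methylene that is not neopentylic, its β-face is closed by the syn-axial C19 and C20 methyls, ring B, C9, C11 and C13–C15 are polar-deactivated by the two acetoxy groups (reinforced by HFIP hydrogen bonding to the ester carbonyls) and the bulky silyl groups disfavour the tertiary C13–H, after which the hydroxyl rebounds on the same α-face to give the equatorial 2α-alcohol that HFIP hydrogen bonding protects from over-oxidation; the closest known reactions are the C2-selective oxidations and halogenations of sclareolide and manganese-catalysed rebound hydroxylation of simple methylenes in fluorinated alcohols.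

**Step 5**
Reactants: 5 (13S)-2α-hydroxylabdane-8α,15-diyl diacetate
Product: 6 (13S)-2α-hydroxylabd-8(17)-en-15-yl acetate
Conditions: NaHCO3 (3 equiv), DMSO, 150 °C, 3 h
Reagents that add atoms: none
Why: Bicarbonate-buffered thermal elimination of acetic acid from the tertiary equatorial 8α-acetate (a known reaction of 8α-acetoxylabdanes) gives mainly the exocyclic alkene 6 with some Δ7 isomer 7, both productive in the next step, while the primary acetate and the secondary 2α-OH are inert under these non-electrophilic conditions.

**Step 6**
Reactants: 6 (13S)-2α-hydroxylabd-8(17)-en-15-yl acetate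
Product: 8 (13S)-labd-7-ene-2α,15-diol, via 2α-hydroxylabd-7-en-15-yl acetate 7 (not isolated)
Conditions: Co(salen)Cl (3 mol %; salen = N,N′-bis(3,5-di-tert-butylsalicylidene)-1,2-cyclohexanediaminate), PhSiH3 (6 mol %), C6H6, rt, Ar; then K2CO3, MeOH, rt
Reagents that add atoms: none
Why: In this cobalt-hydride hydrogen-atom-transfer isomerisation (Shenvi type), reversible H-atom addition to the 1,1-disubstituted alkene gives the tertiary C8 radical, which returns a hydrogen from the open C7 methylene and not from the shielded tertiary C9–H, and the trisubstituted Δ7 product no longer accepts a hydrogen atom, so both olefin isomers converge on 7 before K2CO3/MeOH transesterification frees the primary alcohol without touching a stereocentre.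

**Step 7**
Reactants: 8 (13S)-labd-7-ene-2α,15-diol; 9 (E)-4-hydroxycinnamic acid (trans-p-coumaric acid)
Product: 10 (13S)-2α-hydroxylabd-7-en-15-yl (E)-4-hydroxycinnamate
Conditions: PPh3 (1.2 equiv), DIAD (1.2 equiv), THF, 0 °C to rt
Reagents that add atoms: none
Why: In this Mitsunobu esterification the carboxylic acid is engaged in preference to the far less acidic phenol and only the primary C15 alkoxyphosphonium ion is displaced, because backside attack at C2 would have to come from the β-face blocked by the syn-axial C19 and C20 methyls, so no protecting group is needed and C2 keeps its configuration.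

**Step 8**
Reactants: 10 (13S)-2α-hydroxylabd-7-en-15-yl (E)-4-hydroxycinnamate
Product: 11 (13S)-2α-hydroxylabd-7-en-15-yl (Z)-4-hydroxycinnamate (target)
Conditions: fac-Ir(ppy)3 (1 mol %), MeCN, 450 nm LEDs, rt, Ar; preparative HPLC, recovered 10 recycled
Reagents that add atoms: none
Why: Triplet energy transfer from the excited trivalent iridium sensitiser to the planar E-cinnamate gives a twisted triplet that relaxes to both isomers, while the less conjugated Z-ester is sensitised more slowly and accumulates (contra-thermodynamic E→Z photoisomerisation of cinnamates), with no stereocentre involved and the isolated Δ7 alkene inert.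

**Compound list**
1 | (−)-sclareol, (13R)-labd-14-ene-8α,13-diol (trans-decalin, 5α-H, 9α-H, 10β-CH3, 8β-CH3) | C[C@@]1(O)CC[C@H]2C(C)(C)CCC[C@]2(C)[C@H]1CC[C@@](C)(O)C=C | starting material
2 | sclareol diacetate, (13R)-labd-14-ene-8α,13-diyl diacetate | C[C@@]1(OC(C)=O)CC[C@H]2C(C)(C)CCC[C@]2(C)[C@H]1CC[C@@](C)(OC(C)=O)C=C | intermediate
3 | (13E)-labd-13-ene-8α,15-diyl diacetate | C[C@@]1(OC(C)=O)CC[C@H]2C(C)(C)CCC[C@]2(C)[C@H]1CC/C(C)=C/COC(C)=O | intermediate
4 | (13S)-labdane-8α,15-diyl diacetate | C[C@@]1(OC(C)=O)CC[C@H]2C(C)(C)CCC[C@]2(C)[C@H]1CC[C@H](C)CCOC(C)=O | intermediate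
5 | (13S)-2α-hydroxylabdane-8α,15-diyl diacetate (equatorial 2α-OH) | C[C@@]1(OC(C)=O)CC[C@H]2C(C)(C)C[C@H](O)C[C@]2(C)[C@H]1CC[C@H](C)CCOC(C)=O | intermediate
6 | (13S)-2α-hydroxylabd-8(17)-en-15-yl acetate | C=C1CC[C@H]2C(C)(C)C[C@H](O)C[C@]2(C)[C@H]1CC[C@H](C)CCOC(C)=O | intermediate
7 | (13S)-2α-hydroxylabd-7-en-15-yl acetate | CC1=CC[C@H]2C(C)(C)C[C@H](O)C[C@]2(C)[C@H]1CC[C@H](C)CCOC(C)=O | intermediate
8 | (13S)-labd-7-ene-2α,15-diol | CC1=CC[C@H]2C(C)(C)C[C@H](O)C[C@]2(C)[C@H]1CC[C@H](C)CCO | intermediate
9 | (E)-4-hydroxycinnamic acid (trans-p-coumaric acid) | OC(=O)/C=C/c1ccc(O)cc1 | starting material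
10 | (13S)-2α-hydroxylabd-7-en-15-yl (E)-4-hydroxycinnamate | CC1=CC[C@H]2C(C)(C)C[C@H](O)C[C@]2(C)[C@H]1CC[C@H](C)CCOC(=O)/C=C/c1ccc(O)cc1 | intermediate
11 | (13S)-2α-hydroxylabd-7-en-15-yl (Z)-4-hydroxycinnamate, CNP0301213.1 | CC1=CC[C@H]2C(C)(C)C[C@H](O)C[C@]2(C)[C@H]1CC[C@H](C)CCOC(=O)/C=C\c1ccc(O)cc1 | target

**Step count**
Total steps: 8. Longest linear sequence: 8 steps, from (−)-sclareol 1.

**Three steps most likely to fail**

Step 4 (the proposed new hydroxylation). The risks are oxidation at C3, C12 or the tertiary C13–H, over-oxidation to the 2-ketone and low conversion; both catalyst antipodes would be tried, since ligand chirality changes the C2:C3 ratio. The fallback uses known chemistry, sets out from 4 and comes back at 5. Compound 4 is oxidised at C2 to the ketone by quinuclidine-mediated anodic oxidation (quinuclidine, Me4NBF4, HFIP/MeCN, O2, carbon anode, constant current), the method that turns sclareolide into its 2-ketone, giving (13S)-2-oxolabdane-8α,15-diyl diacetate F1. F1 is then reduced by electron transfer (SmI2 2.2 equiv, H2O, Et3N, THF, 0 °C, about one minute, so the acetates are spared). The ketyl-derived carbanion is protonated to the more stable equatorial alcohol, as in dissolving-metal reductions of ring ketones flanked by syn-axial methyls, which gives 5. A hydride reagent would attack the open α-face and give the axial 2β-epimer instead.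

Step 6 (exo → endo isomerisation). The risks are formation of the tetrasubstituted Δ8 isomer, which cannot be funnelled further, or incomplete isomerisation, giving mixtures that are hard to separate. The fallback replaces the radical path by an ionic one, sets out from 5 and comes back at 7. The tertiary acetate of 5 is ionised under kinetic low-temperature superacid conditions (FSO3H, 2-nitropropane, −78 °C, Et3N quench), the medium in which bicyclic C8 cations of the drimane and labdane series lose the axial 7α-H preferentially. Olefin isomers are removed on AgNO3–SiO2 and 7 is methanolysed to 8 as in the second half of step 6. This fallback makes no new compound, F0.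

Step 8 (E→Z photoisomerisation). The risks are a photostationary mixture that is only moderately Z-rich and a difficult E/Z separation. The fallback sets the Z-alkene by alkyne semi-reduction, sets out from 8 and comes back at 11. Mitsunobu esterification of 8 (PPh3, DIAD, THF, 0 °C) with commercial 3-(4-hydroxyphenyl)prop-2-ynoic acid (OC(=O)C#Cc1ccc(O)cc1) gives (13S)-2α-hydroxylabd-7-en-15-yl 3-(4-hydroxyphenyl)prop-2-ynoate F2. Semi-hydrogenation of F2 over Lindlar catalyst (Pd on CaCO3 poisoned with Pb(OAc)2, quinoline, H2 1 atm, EtOAc, rt) adds hydrogen syn to give the Z-cinnamate 11 directly; the trisubstituted Δ7 alkene is not reduced.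

**Further compounds**
F1 | step 4 | (13S)-2-oxolabdane-8α,15-diyl diacetate | C[C@@]1(OC(C)=O)CC[C@H]2C(C)(C)CC(=O)C[C@]2(C)[C@H]1CC[C@H](C)CCOC(C)=O
F0 | step 6 | none | none
F2 | step 8 | (13S)-2α-hydroxylabd-7-en-15-yl 3-(4-hydroxyphenyl)prop-2-ynoate | CC1=CC[C@H]2C(C)(C)C[C@H](O)C[C@]2(C)[C@H]1CC[C@H](C)CCOC(=O)C#Cc1ccc(O)cc1
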